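**Strategy**

Each benzene ring of the target carries, going round, C1-CH2O, C2-Br, C3-Br, C4-OH, C5-OH, C6-Br. C1-C2 is read as the two carbons of a bromoalkyne, and C3 to C6 as the Br-C=C(O)-C(O)=C-Br diene of a 2,5-dibromo-3,4-dioxythiophene 1,1-dioxide; this is what permits a benzannulation.
The retrosynthesis first puts four methoxymethyl groups back on the phenols, then cuts the ring bonds C2-C3 and C1-C6 in both rings at once. This leaves a CH2-O-CH2-linked bis(bromoalkyne) and two equivalents of one symmetric sulfone diene.
Forward, the central ether chain is bought intact as dipropargyl ether and brominated at both alkyne termini. The diene comes from a commercial 3,4-dihydroxythiophene diester by acetal protection, saponification, decarboxylation, dibromination and S-oxidation.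
The two arenes then arise together, one at each end of the chain, by Diels-Alder addition and loss of SO2, with all six C-Br bonds already in place; acid unmasks the four phenols.
The target is achiral, with no stereocenter or stereogenic double bond, so there is no stereochemistry to set.

Key step: step 7

Remark: 1 and 9 are taken as purchasable, dimethyldioxirane is used as a freshly prepared acetone solution, and 10 is kept in solution throughout because small 1-bromoalkynes can decompose violently when neat.

**Route**

Step 1
Reactants: 1 diethyl 3,4-dihydroxythiophene-2,5-dicarboxylate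
Product: 2 diethyl 3,4-bis(methoxymethoxy)thiophene-2,5-dicarboxylate
Conditions: MOMCl (2.5 equiv), K2CO3 (3 equiv), DMF, 0 °C to rt
Reagents that add atoms: chloromethyl methyl ether, COCCl
Why: Williamson-type O-alkylation: K2CO3 deprotonates the two acidic enolic hydroxyls and the hard electrophile MOMCl is captured at oxygen, leaving the esters untouched.

Step 2
Reactants: 2 diethyl 3,4-bis(methoxymethoxy)thiophene-2,5-dicarboxylate
Product: 4 3,4-bis(methoxymethoxy)thiophene-2,5-dicarboxylic acid, via disodium dicarboxylate 3 (not isolated)
Conditions: NaOH (6 equiv), EtOH/H2O, 70 °C; then 1 M HCl to pH 3, 0 °C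
Reagents that add atoms: sodium hydroxide, [Na+].[OH-]
Why: Saponification (base-mediated acyl substitution) of both ethyl esters, to which the base-stable acetals are inert, followed by brief cold acidification at a pH the aryl acetals should tolerate.

Step 3
Reactants: 4 3,4-bis(methoxymethoxy)thiophene-2,5-dicarboxylic acid
Product: 5 3,4-bis(methoxymethoxy)thiophene
Conditions: Cu2O (10 mol%), 1,10-phenanthroline (20 mol%), NMP/quinoline (3:1), 160 °C, N2
Reagents that add atoms: none
Why: Copper-catalysed protodecarboxylation of a heteroaryl 2-carboxylic acid, the classical exit from 3,4-dialkoxythiophene-2,5-dicarboxylic acids, run in a basic medium that protects the acetals.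

Step 4
Reactants: 5 3,4-bis(methoxymethoxy)thiophene
Product: 6 2,5-dibromo-3,4-bis(methoxymethoxy)thiophene
Conditions: NBS (2.05 equiv), NaHCO3 (solid), DMF, -10 to 0 °C, dark
Reagents that add atoms: N-bromosuccinimide, O=C1CCC(=O)N1Br
Why: Electrophilic aromatic substitution: the two free alpha positions of the electron-rich 3,4-dialkoxythiophene are the only ring C-H sites and should take up bromine from NBS without release of strong acid.

Step 5
Reactants: 6 2,5-dibromo-3,4-bis(methoxymethoxy)thiophene
Product: 8 2,5-dibromo-3,4-bis(methoxymethoxy)thiophene 1,1-dioxide, via thiophene 1-oxide 7 (not isolated)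
Conditions: dimethyldioxirane (3 equiv, acetone solution), CH2Cl2, -20 °C to rt
Reagents that add atoms: dimethyldioxirane, CC1(C)OO1
Why: Electrophilic oxygen transfer from the dioxirane to sulfur (thiophene S-oxidation to the 1,1-dioxide) under neutral conditions that spare the acetals; the non-aromatic S-oxide 7 should be oxidized faster than 6, and the four ring substituents keep the resulting diene from dimerizing.

Step 6
Reactants: 9 dipropargyl ether
Product: 10 bis(3-bromoprop-2-yn-1-yl) ether
Conditions: NBS (2.2 equiv), AgNO3 (10 mol%), acetone, rt, dark; solvent exchange into PhCl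
Reagents that add atoms: N-bromosuccinimide, O=C1CCC(=O)N1Br
Why: AgNO3-catalysed electrophilic bromination of terminal alkynes with NBS, a standard route to 1-bromoalkynes that leaves the propargylic ether untouched.

Step 7
Reactants: 8 2,5-dibromo-3,4-bis(methoxymethoxy)thiophene 1,1-dioxide; 10 bis(3-bromoprop-2-yn-1-yl) ether
Product: 14 bis[2,3,6-tribromo-4,5-bis(methoxymethoxy)benzyl] ether, via first bridged sulfone adduct 11 (not isolated), via mono-arene bromoalkyne 12 (not isolated), via second bridged sulfone adduct 13 (not isolated)
Conditions: 8 (2.6 equiv), 2,6-di-tert-butyl-4-methylpyridine (10 mol%), PhCl, 110 to 130 °C, slow Ar sweep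
Reagents that add atoms: none
Why: The sulfone 8 is a non-aromatic, s-cis-fixed diene, so each bromoalkyne of 10 should undergo a concerted [4+2] cycloaddition across C2 and C5 of the heterocycle to give a 7-thiabicyclo[2.2.1]hepta-2,5-diene 7,7-dioxide (11, later 13), which loses SO2 irreversibly by cheletropic extrusion and aromatizes without an oxidant. The closest known reaction type is the Diels-Alder reaction of tetrasubstituted thiophene 1,1-dioxides with alkynes followed by SO2 loss to give benzenes. Each of the two benzene rings is closed by an intermolecular suprafacial [4+2] cycloaddition that forms both new ring C-C bonds (thiophene C2 and C5 to the two alkyne carbons) in one event, the six-membered carbocycle being unveiled when the one-atom sulfur bridge leaves. No stereocenter survives, because the bridgehead carbons of 11 and 13 become arene carbons. The step needs chemoselectivity for cross-cycloaddition over diene self-dimerization and complete twofold conversion, which the fully substituted diene with bromine on both termini, the excess of 8 and the irreversible SO2 loss should secure; regiochemistry is not an issue because 8 has a mirror plane through sulfur and the C3-C4 bond, so either alkyne orientation gives the same ring. The hindered pyridine and the argon sweep keep SO2-derived acid away from the four acetals.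

Step 8
Reactants: 14 bis[2,3,6-tribromo-4,5-bis(methoxymethoxy)benzyl] ether
Product: 15 bis(2,3,6-tribromo-4,5-dihydroxybenzyl) ether
Conditions: CF3CO2H/CH2Cl2 (1:4), 0 °C to rt; then cold H2O work-up
Reagents that add atoms: none
Why: Acid-catalysed cleavage of the four aryl methoxymethyl acetals (acetal deprotection) through loss of the methoxymethyl cation from the protonated acetal; with no alcohol or water as solvent, the central dibenzyl ether, on electron-poor rings and flanked by ortho bromines, should not ionize.

**Compound list**

1 | diethyl 3,4-dihydroxythiophene-2,5-dicarboxylate | CCOC(=O)c1sc(C(=O)OCC)c(O)c1O | starting material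
2 | diethyl 3,4-bis(methoxymethoxy)thiophene-2,5-dicarboxylate | CCOC(=O)c1sc(C(=O)OCC)c(OCOC)c1OCOC | intermediate
3 | disodium 3,4-bis(methoxymethoxy)thiophene-2,5-dicarboxylate | COCOc1c(C(=O)[O-])sc(C(=O)[O-])c1OCOC.[Na+].[Na+] | intermediate
4 | 3,4-bis(methoxymethoxy)thiophene-2,5-dicarboxylic acid | COCOc1c(C(=O)O)sc(C(=O)O)c1OCOC | intermediate
5 | 3,4-bis(methoxymethoxy)thiophene | COCOc1cscc1OCOC | intermediate
6 | 2,5-dibromo-3,4-bis(methoxymethoxy)thiophene | COCOc1c(Br)sc(Br)c1OCOC | intermediate
7 | 2,5-dibromo-3,4-bis(methoxymethoxy)thiophene 1-oxide | COCOC1=C(Br)S(=O)C(Br)=C1OCOC | intermediate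
8 | 2,5-dibromo-3,4-bis(methoxymethoxy)thiophene 1,1-dioxide | COCOC1=C(Br)S(=O)(=O)C(Br)=C1OCOC | intermediate
9 | dipropargyl ether | C#CCOCC#C | starting material
10 | bis(3-bromoprop-2-yn-1-yl) ether | BrC#CCOCC#CBr | intermediate
11 | 1,2,4-tribromo-3-{[(3-bromoprop-2-yn-1-yl)oxy]methyl}-5,6-bis(methoxymethoxy)-7-thiabicyclo[2.2.1]hepta-2,5-diene 7,7-dioxide | BrC#CCOCC1=C(Br)C2(Br)C(OCOC)=C(OCOC)C1(Br)S2(=O)=O | intermediate
12 | 1,2,4-tribromo-3-{[(3-bromoprop-2-yn-1-yl)oxy]methyl}-5,6-bis(methoxymethoxy)benzene | COCOc1c(OCOC)c(Br)c(COCC#CBr)c(Br)c1Br | intermediate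
13 | 1,2,4-tribromo-5,6-bis(methoxymethoxy)-3-({[2,3,6-tribromo-4,5-bis(methoxymethoxy)benzyl]oxy}methyl)-7-thiabicyclo[2.2.1]hepta-2,5-diene 7,7-dioxide | COCOc1c(OCOC)c(Br)c(COCC2=C(Br)C3(Br)C(OCOC)=C(OCOC)C2(Br)S3(=O)=O)c(Br)c1Br | intermediate
14 | bis[2,3,6-tribromo-4,5-bis(methoxymethoxy)benzyl] ether | COCOc1c(OCOC)c(Br)c(COCc2c(Br)c(OCOC)c(OCOC)c(Br)c2Br)c(Br)c1Br | intermediate
15 | bis(2,3,6-tribromo-4,5-dihydroxybenzyl) ether | Oc1c(O)c(Br)c(COCc2c(Br)c(O)c(O)c(Br)c2Br)c(Br)c1Br | target

**Step count and risks**

Total step count: 8. Longest linear sequence: 7 steps (steps 1, 2, 3, 4, 5, 7, 8, from 1 to 15); step 6 is a one-step side branch that joins at step 7.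

The three steps most likely to fail:

Step 7. The cycloaddition at the hindered, only weakly polarized bromoalkyne may be slower than thermal breakdown of the bromoalkyne and of the sulfone diene, or the sequence may stall after the first ring has formed. The fallback changes the dienophile and moves one bromination per ring to the end. It sets out from 9 and 8 and comes back at 14. Heating the thermally robust, unhindered dipropargyl ether 9 with an excess of 8 under the conditions of step 7 should lead through 1,4-dibromo-5,6-bis(methoxymethoxy)-2-[(prop-2-yn-1-yloxy)methyl]-7-thiabicyclo[2.2.1]hepta-2,5-diene 7,7-dioxide F1, then by loss of SO2 to 1,4-dibromo-2,3-bis(methoxymethoxy)-5-[(prop-2-yn-1-yloxy)methyl]benzene F2. A second cycloaddition should give 1,4-dibromo-2-({[2,5-dibromo-3,4-bis(methoxymethoxy)benzyl]oxy}methyl)-5,6-bis(methoxymethoxy)-7-thiabicyclo[2.2.1]hepta-2,5-diene 7,7-dioxide F3, and a second loss of SO2 should give bis[2,5-dibromo-3,4-bis(methoxymethoxy)benzyl] ether F4. Each ring of this ether has a single free C-H, para to an acetal oxygen. Electrophilic aromatic bromination with NBS in MeCN in the dark, with gentle warming if needed, should fill it and give 14.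

Step 5. Oxygen transfer to a sulfur atom that is flanked and deactivated by two bromines may be slow. The oxidant would then be consumed by the enol ether double bonds or the acetal C-H bonds, or the reaction would stop at partial oxidation. The fallback inverts the order of bromination and oxidation. It sets out from 5 and comes back at 8. The unbrominated, more nucleophilic thiophene 5 should be oxidized by dimethyldioxirane in CH2Cl2 at low temperature through 3,4-bis(methoxymethoxy)thiophene 1-oxide F5 to 3,4-bis(methoxymethoxy)thiophene 1,1-dioxide F6. This sulfone is then brominated at once, cold, with NBS at its two alpha carbons. These are the nucleophilic carbons of a beta-alkoxy vinyl sulfone, and the reaction is analogous to the alpha-bromination of beta-alkoxy enones. The product should be 8.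

Step 8. Once the first phenols are free, acid may ionize the para-hydroxybenzylic C-O bond (quinone methide pathway), so that the central ether is cleaved or exchanged while the last acetals are still being removed. The fallback accepts this cleavage and rebuilds the ether. It sets out from 14 and comes back at 15. Aqueous HCl in THF at about 50 °C should remove all four acetals and hydrolyse the benzylic ether, giving two equivalents of 2,3,6-tribromo-4,5-dihydroxybenzyl alcohol F7. This alcohol, in concentrated solution in 1,2-dichloroethane with catalytic p-toluenesulfonic acid over 4 Å molecular sieves, should self-condense by dehydrative etherification to 15. C-alkylation is excluded because every ring position is substituted.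

Further compounds
F1 | step 7 | 1,4-dibromo-5,6-bis(methoxymethoxy)-2-[(prop-2-yn-1-yloxy)methyl]-7-thiabicyclo[2.2.1]hepta-2,5-diene 7,7-dioxide | C#CCOCC1=CC2(Br)C(OCOC)=C(OCOC)C1(Br)S2(=O)=O
F2 | step 7 | 1,4-dibromo-2,3-bis(methoxymethoxy)-5-[(prop-2-yn-1-yloxy)methyl]benzene | COCOc1c(OCOC)c(Br)c(COCC#C)cc1Br
F3 | step 7 | 1,4-dibromo-2-({[2,5-dibromo-3,4-bis(methoxymethoxy)benzyl]oxy}methyl)-5,6-bis(methoxymethoxy)-7-thiabicyclo[2.2.1]hepta-2,5-diene 7,7-dioxide | COCOc1c(OCOC)c(Br)c(COCC2=CC3(Br)C(OCOC)=C(OCOC)C2(Br)S3(=O)=O)cc1Br
F4 | step 7 | bis[2,5-dibromo-3,4-bis(methoxymethoxy)benzyl] ether | COCOc1c(OCOC)c(Br)c(COCc2cc(Br)c(OCOC)c(OCOC)c2Br)cc1Br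
F5 | step 5 | 3,4-bis(methoxymethoxy)thiophene 1-oxide | COCOC1=CS(=O)C=C1OCOC
F6 | step 5 | 3,4-bis(methoxymethoxy)thiophene 1,1-dioxide | COCOC1=CS(=O)(=O)C=C1OCOC
F7 | step 8 | 2,3,6-tribromo-4,5-dihydroxybenzyl alcohol | OCc1c(Br)c(Br)c(O)c(O)c1Br
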